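Ring A is not carried through the synthesis but built near the end: its guaiacol pattern (C4′–OH next to C3′–OMe, chain at C1′ para to the hydroxyl) is the dehydrogenated form of a 4-alkyl-2-methoxycyclohex-2-enone. One amine-catalysed Robinson annulation joins 1-methoxybut-3-en-2-one to an aldehyde in which C1 of the heptane chain is extended by two carbons, forming C1′–C6′ and C2′–C3′ and closing ring A. The aldehyde already holds the C3/C5 syn-diacetate of the target and benzyl-protected ring B, so that aromatisation delivers the ring A phenol free and a single hydrogenolysis ends the route.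

Key step: step 9

Remark: chain atoms are numbered as in the target (C1 carries ring A, C7 ring B; ring A atoms C1′–C6′ with C3′–OMe and C4′–OH), and 4-allyl-2,6-dimethoxyphenol, hept-6-en-2-one and N,2-dimethoxy-N-methylacetamide are taken to be catalogue chemicals.

Step 1
Reactants: 1 4-allyl-2,6-dimethoxyphenol
Product: 2 5-allyl-2-(benzyloxy)-1,3-dimethoxybenzene
Conditions: BnBr, K2CO3, DMF, 60 °C
Reagents that add atoms: benzyl bromide, BrCc1ccccc1
Why: Williamson etherification of the phenoxide; the benzyl ether shields the oxidation-prone ring B phenol from the boron, osmium and palladium/oxygen chemistry ahead and can be removed at the end without touching acetates.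

Step 2
Reactants: 2 5-allyl-2-(benzyloxy)-1,3-dimethoxybenzene
Product: 4 3-[4-(benzyloxy)-3,5-dimethoxyphenyl]propan-1-ol, via alkylborane 3 (not isolated)
Conditions: 9-BBN, THF, 0 °C → rt; then aq NaOH, H2O2, 0 °C → rt
Reagents that add atoms: hydrogen peroxide, OO
Why: Brown hydroboration–oxidation: the bulky dialkylborane adds anti-Markovnikov to the terminal alkene and the C–B bond is oxidised to the primary alcohol.

Step 3
Reactants: 4 3-[4-(benzyloxy)-3,5-dimethoxyphenyl]propan-1-ol
Product: 5 3-[4-(benzyloxy)-3,5-dimethoxyphenyl]propanal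
Conditions: TEMPO (10 mol%), PhI(OAc)2, CH2Cl2, rt
Reagents that add atoms: none
Why: TEMPO/PhI(OAc)2 oxidation: the oxoammonium salt oxidises the primary alcohol and, without water, stops at the aldehyde while the benzyl ether and the electron-rich ring are left alone.

Step 4
Reactants: 6 hept-6-en-2-one, 5 3-[4-(benzyloxy)-3,5-dimethoxyphenyl]propanal
Product: 8 (3S)-1-[4-(benzyloxy)-3,5-dimethoxyphenyl]-3-hydroxydec-9-en-5-one, via enol borinate 7 (not isolated)
Conditions: (−)-Ipc2BCl, Et3N, Et2O, 0 °C (6 → 7); then 5, −78 → −20 °C; then H2O2, MeOH, pH 7 buffer, 0 °C → rt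
Reagents that add atoms: none
Why: Paterson boron aldol: Ipc2BCl/Et3N enolises the methyl ketone on its methyl side, and the pinene-derived ligands of (−)-Ipc2BCl (the antipode that sends the enolate to the re face of the aldehyde) set the carbinol as (S), which is C5 of the target, under reagent control.

Step 5
Reactants: 8 (3S)-1-[4-(benzyloxy)-3,5-dimethoxyphenyl]-3-hydroxydec-9-en-5-one
Product: 10 (3S,5R)-1-[4-(benzyloxy)-3,5-dimethoxyphenyl]dec-9-ene-3,5-diol, via boron chelate 9 (not isolated)
Conditions: Et2BOMe, THF/MeOH (4:1), −78 °C; then NaBH4, −78 °C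
Reagents that add atoms: none
Why: Narasaka–Prasad reduction: Et2BOMe ties hydroxyl and ketone into a six-membered chelate and NaBH4 delivers hydride externally and axially to its half-chair, which sets the new carbinol (C3 of the target, R) syn to the existing one by 1,3-induction; boron leaves again as Et2BOMe on methanol co-evaporation.

Step 6
Reactants: 10 (3S,5R)-1-[4-(benzyloxy)-3,5-dimethoxyphenyl]dec-9-ene-3,5-diol
Product: 11 (3S,5R)-1-[4-(benzyloxy)-3,5-dimethoxyphenyl]dec-9-ene-3,5-diyl diacetate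
Conditions: Ac2O, pyridine, DMAP (5 mol%), CH2Cl2, rt
Reagents that add atoms: acetic anhydride, CC(=O)OC(C)=O
Why: DMAP-catalysed O-acylation with retention at both carbinols installs the two acetates of the target now, so that no later diol deprotection or selective ester cleavage is needed.

Step 7
Reactants: 11 (3S,5R)-1-[4-(benzyloxy)-3,5-dimethoxyphenyl]dec-9-ene-3,5-diyl diacetate
Product: 12 (3S,5R)-1-[4-(benzyloxy)-3,5-dimethoxyphenyl]-9-oxononane-3,5-diyl diacetate
Conditions: OsO4 (2 mol%), NaIO4, 2,6-lutidine, dioxane/H2O (3:1), rt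
Reagents that add atoms: osmium tetroxide, O=[Os](=O)(=O)=O; sodium periodate, [Na+].[O-]I(=O)(=O)=O
Why: Lemieux–Johnson cleavage: catalytic osmylation of the terminal alkene and periodate scission of the diol give the aldehyde in one flask with loss of the terminal carbon, and the lutidine-buffered medium spares the acetates, the benzyl ether and the electron-rich arene that ozone would endanger.

Step 8
Reactants: 13 N,2-dimethoxy-N-methylacetamide, 14 vinylmagnesium bromide
Product: 15 1-methoxybut-3-en-2-one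
Conditions: THF, −10 → 0 °C; inverse quench into cold 1 M HCl/Et2O; distilled and kept cold over BHT
Reagents that add atoms: none
Why: Weinreb ketone synthesis: magnesium chelation by the N-methoxy group holds the adduct until work-up so that the Grignard reagent adds only once, and the inverse acidic quench keeps the released hydroxylamine protonated so that it cannot add to the enone.

Step 9
Reactants: 12 (3S,5R)-1-[4-(benzyloxy)-3,5-dimethoxyphenyl]-9-oxononane-3,5-diyl diacetate, 15 1-methoxybut-3-en-2-one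
Product: 17 (3R,5S)-7-[4-(benzyloxy)-3,5-dimethoxyphenyl]-1-(3-methoxy-4-oxocyclohex-2-en-1-yl)heptane-3,5-diyl diacetate as a mixture of ring epimers, via keto aldehyde 16 (not isolated)
Conditions: 15 (1.5 equiv), (S)-α,α-diphenylprolinol trimethylsilyl ether (10 mol%), ethyl 3,4-dihydroxybenzoate (20 mol%), toluene, 4 °C → rt; volatiles removed; then Bn2NH·CF3CO2H (30 mol%), 4 Å MS, toluene, 60 °C
Reagents that add atoms: none
Why: The hindered secondary amine turns aldehyde 12 into its enamine, whose α-carbon (future C1′) adds to the terminal carbon of 15 (future C6′) and gives the 1,5-keto aldehyde 16 after hydrolysis. The dibenzylammonium salt then activates the aldehyde as an iminium ion while the ketone enolises toward its methoxy-bearing carbon (C3′), which attacks the aldehyde carbon (C2′) and loses water to give the conjugated 2-methoxy enone; this is an amine-catalysed Robinson annulation of an aldehyde with a vinyl ketone, the established way to 4-substituted cyclohex-2-enones. Ring A closes in a favoured 6-(enolendo)-exo-trig aldol. The only new stereocentre is the ring carbon C1′, which the catalyst may bias but which needs no control because it becomes sp2 on aromatisation, and C3 and C5 are remote and untouched. The step needs regiochemistry only: closure from the other α-carbon of the ketone, or from the aldehyde α-carbon onto the ketone, would make four-membered rings, so connectivity alone puts the chain para to the future hydroxyl and meta to the methoxy group, while the bulky catalyst suppresses aldehyde self-aldol and the neutral, water-poor medium preserves both acetates, the benzyl ether and the enol ether.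

Step 10
Reactants: 17 (3R,5S)-7-[4-(benzyloxy)-3,5-dimethoxyphenyl]-1-(3-methoxy-4-oxocyclohex-2-en-1-yl)heptane-3,5-diyl diacetate
Product: 19 (3R,5S)-7-[4-(benzyloxy)-3,5-dimethoxyphenyl]-1-(4-hydroxy-3-methoxyphenyl)heptane-3,5-diyl diacetate, via cyclohexadienone 18 (not isolated)
Conditions: Pd(OCOCF3)2 (5 mol%), 2-(dimethylamino)pyridine (10 mol%), TsOH·H2O (20 mol%), O2 (1 atm), DMSO, 80 °C
Reagents that add atoms: none
Why: Palladium-catalysed aerobic dehydrogenation of a cyclohexenone: palladation at the α′-carbon and β-hydride elimination give dienone 18, which tautomerises to the guaiacol and thereby erases the ring stereocentre of 17, while dioxygen reoxidises the palladium and the esters and benzyl ether are inert.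

Step 11
Reactants: 19 (3R,5S)-7-[4-(benzyloxy)-3,5-dimethoxyphenyl]-1-(4-hydroxy-3-methoxyphenyl)heptane-3,5-diyl diacetate
Product: 20 (3R,5S)-1-(4-hydroxy-3-methoxyphenyl)-7-(4-hydroxy-3,5-dimethoxyphenyl)heptane-3,5-diyl diacetate
Conditions: H2 (1 atm), 10% Pd/C, EtOAc, rt
Reagents that add atoms: none
Why: Catalytic hydrogenolysis of the aryl benzyl ether frees the ring B phenol under neutral conditions that leave the secondary acetates, both stereocentres and the ring A guaiacol unchanged.

Compound list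
1 | 4-allyl-2,6-dimethoxyphenol | C=CCc1cc(OC)c(O)c(OC)c1 | starting material
2 | 5-allyl-2-(benzyloxy)-1,3-dimethoxybenzene | C=CCc1cc(OC)c(OCc2ccccc2)c(OC)c1 | intermediate
3 | 9-{3-[4-(benzyloxy)-3,5-dimethoxyphenyl]propyl}-9-borabicyclo[3.3.1]nonane | COc1cc(CCCB2C3CCCC2CCC3)cc(OC)c1OCc1ccccc1 | intermediate (not isolated)
4 | 3-[4-(benzyloxy)-3,5-dimethoxyphenyl]propan-1-ol | COc1cc(CCCO)cc(OC)c1OCc1ccccc1 | intermediate
5 | 3-[4-(benzyloxy)-3,5-dimethoxyphenyl]propanal | COc1cc(CCC=O)cc(OC)c1OCc1ccccc1 | intermediate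
6 | hept-6-en-2-one | CC(=O)CCCC=C | starting material
7 | (hepta-1,6-dien-2-yloxy)diisopinocampheylborane, Ipc groups from (+)-α-pinene (enol borinate of 6) | C=CCCCC(=C)OB([C@@H]1C[C@@H]2C[C@H]([C@H]1C)C2(C)C)[C@@H]1C[C@@H]2C[C@H]([C@H]1C)C2(C)C | intermediate (not isolated)
8 | (3S)-1-[4-(benzyloxy)-3,5-dimethoxyphenyl]-3-hydroxydec-9-en-5-one | C=CCCCC(=O)C[C@H](CCc1cc(OC)c(OCc2ccccc2)c(OC)c1)O | intermediate
9 | (3S)-1-[4-(benzyloxy)-3,5-dimethoxyphenyl]-3-[(diethylboranyl)oxy]dec-9-en-5-one (boron chelate of 8, ketone oxygen coordinated to boron) | C=CCCCC(=O)C[C@H](CCc1cc(OC)c(OCc2ccccc2)c(OC)c1)OB(CC)CC | intermediate (not isolated)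
10 | (3S,5R)-1-[4-(benzyloxy)-3,5-dimethoxyphenyl]dec-9-ene-3,5-diol (syn) | C=CCCC[C@H](C[C@H](CCc1cc(OC)c(OCc2ccccc2)c(OC)c1)O)O | intermediate
11 | (3S,5R)-1-[4-(benzyloxy)-3,5-dimethoxyphenyl]dec-9-ene-3,5-diyl diacetate | C=CCCC[C@H](C[C@H](CCc1cc(OC)c(OCc2ccccc2)c(OC)c1)OC(C)=O)OC(C)=O | intermediate
12 | (3S,5R)-1-[4-(benzyloxy)-3,5-dimethoxyphenyl]-9-oxononane-3,5-diyl diacetate | O=CCCC[C@H](C[C@H](CCc1cc(OC)c(OCc2ccccc2)c(OC)c1)OC(C)=O)OC(C)=O | intermediate
13 | N,2-dimethoxy-N-methylacetamide | COCC(=O)N(C)OC | starting material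
14 | vinylmagnesium bromide | C=C[Mg]Br | starting material
15 | 1-methoxybut-3-en-2-one | COCC(=O)C=C | intermediate
16 | (3S,5R)-1-[4-(benzyloxy)-3,5-dimethoxyphenyl]-8-formyl-12-methoxy-11-oxododecane-3,5-diyl diacetate (both C8 epimers) | COCC(=O)CCC(C=O)CC[C@H](C[C@H](CCc1cc(OC)c(OCc2ccccc2)c(OC)c1)OC(C)=O)OC(C)=O | intermediate (not isolated)
17 | (3R,5S)-7-[4-(benzyloxy)-3,5-dimethoxyphenyl]-1-(3-methoxy-4-oxocyclohex-2-en-1-yl)heptane-3,5-diyl diacetate (both ring epimers) | COC1=CC(CC[C@H](C[C@H](CCc2cc(OC)c(OCc3ccccc3)c(OC)c2)OC(C)=O)OC(C)=O)CCC1=O | intermediate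
18 | (3R,5S)-7-[4-(benzyloxy)-3,5-dimethoxyphenyl]-1-(3-methoxy-4-oxocyclohexa-2,5-dien-1-yl)heptane-3,5-diyl diacetate | COC1=CC(CC[C@H](C[C@H](CCc2cc(OC)c(OCc3ccccc3)c(OC)c2)OC(C)=O)OC(C)=O)C=CC1=O | intermediate (not isolated)
19 | (3R,5S)-7-[4-(benzyloxy)-3,5-dimethoxyphenyl]-1-(4-hydroxy-3-methoxyphenyl)heptane-3,5-diyl diacetate | COc1cc(CC[C@H](C[C@H](CCc2cc(OC)c(OCc3ccccc3)c(OC)c2)OC(C)=O)OC(C)=O)ccc1O | intermediate
20 | (3R,5S)-1-(4-hydroxy-3-methoxyphenyl)-7-(4-hydroxy-3,5-dimethoxyphenyl)heptane-3,5-diyl diacetate | COc1cc(CC[C@H](C[C@H](CCc2cc(OC)c(O)c(OC)c2)OC(C)=O)OC(C)=O)ccc1O | target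

Total step count: 11. Longest linear sequence: 10 steps (steps 1–7 and 9–11 from compound 1; step 8 is a one-step side branch).

Steps most likely to fail

Step 9. Oligomerisation of the vinyl ketone and self-aldol of the aldehyde may outrun the cross Michael addition, or the cyclodehydration may stall at the open keto aldehyde. The fallback gives up building ring A and brings it in ready-made; it sets out from aldehyde 5. Zingerone would be benzylated (BnBr, K2CO3, DMF) to 4-[4-(benzyloxy)-3-methoxyphenyl]butan-2-one F1, and the (−)-Ipc2B enolate of that ketone would be added to 5 as in step 4 to give (5S)-1-[4-(benzyloxy)-3-methoxyphenyl]-7-[4-(benzyloxy)-3,5-dimethoxyphenyl]-5-hydroxyheptan-3-one F2. Narasaka–Prasad reduction (Et2BOMe, NaBH4) should give the syn-diol (3R,5S)-1-[4-(benzyloxy)-3-methoxyphenyl]-7-[4-(benzyloxy)-3,5-dimethoxyphenyl]heptane-3,5-diol F3, and Ac2O/pyridine/DMAP its diacetate F4. Hydrogenolysis of both benzyl ethers (H2, Pd/C, EtOAc) comes back to the route at target 20.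

Step 10. Dehydrogenation may stop short or the enol ether may be hydrolysed by the acid co-catalyst at 80 °C before aromatisation is complete. The fallback oxidises stepwise through a silyl dienol ether and sets out from enone 17. TBSOTf/Et3N (CH2Cl2, 0 °C) would give the cross-conjugated dienol ether (3R,5S)-7-[4-(benzyloxy)-3,5-dimethoxyphenyl]-1-[4-(tert-butyldimethylsilyloxy)-3-methoxycyclohexa-2,4-dien-1-yl]heptane-3,5-diyl diacetate F5. Saegusa–Ito oxidation with stoichiometric Pd(OAc)2 (MeCN, rt) comes back to the route at dienone 18, which tautomerises to 19.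

Step 4. Enantioface discrimination by the Ipc ligands is usually incomplete for methyl ketone enolates, and no later step would remove the minor enantiomer. The fallback sets C5 by catalytic hydrogenation instead and sets out from aldehyde 5. Roskamp homologation (ethyl diazoacetate, SnCl2, CH2Cl2) would give ethyl 5-[4-(benzyloxy)-3,5-dimethoxyphenyl]-3-oxopentanoate F6. Noyori hydrogenation (RuCl2[(S)-BINAP], H2, EtOH) should give ethyl (3S)-5-[4-(benzyloxy)-3,5-dimethoxyphenyl]-3-hydroxypentanoate F7. MeNHOMe·HCl/i-PrMgCl (THF, −20 °C) would convert it into (3S)-5-[4-(benzyloxy)-3,5-dimethoxyphenyl]-3-hydroxy-N-methoxy-N-methylpentanamide F8, and excess pent-4-enylmagnesium bromide (THF, 0 °C) comes back to the route at hydroxy ketone 8.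

Further compounds
F1 | step 9 | 4-[4-(benzyloxy)-3-methoxyphenyl]butan-2-one | CC(=O)CCc1ccc(OCc2ccccc2)c(OC)c1
F2 | step 9 | (5S)-1-[4-(benzyloxy)-3-methoxyphenyl]-7-[4-(benzyloxy)-3,5-dimethoxyphenyl]-5-hydroxyheptan-3-one | COc1cc(CCC(=O)C[C@H](CCc2cc(OC)c(OCc3ccccc3)c(OC)c2)O)ccc1OCc1ccccc1
F3 | step 9 | (3R,5S)-1-[4-(benzyloxy)-3-methoxyphenyl]-7-[4-(benzyloxy)-3,5-dimethoxyphenyl]heptane-3,5-diol | COc1cc(CC[C@H](C[C@H](CCc2cc(OC)c(OCc3ccccc3)c(OC)c2)O)O)ccc1OCc1ccccc1
F4 | step 9 | (3R,5S)-1-[4-(benzyloxy)-3-methoxyphenyl]-7-[4-(benzyloxy)-3,5-dimethoxyphenyl]heptane-3,5-diyl diacetate | COc1cc(CC[C@H](C[C@H](CCc2cc(OC)c(OCc3ccccc3)c(OC)c2)OC(C)=O)OC(C)=O)ccc1OCc1ccccc1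
F5 | step 10 | (3R,5S)-7-[4-(benzyloxy)-3,5-dimethoxyphenyl]-1-[4-(tert-butyldimethylsilyloxy)-3-methoxycyclohexa-2,4-dien-1-yl]heptane-3,5-diyl diacetate | COC1=CC(CC[C@H](C[C@H](CCc2cc(OC)c(OCc3ccccc3)c(OC)c2)OC(C)=O)OC(C)=O)CC=C1O[Si](C)(C)C(C)(C)C
F6 | step 4 | ethyl 5-[4-(benzyloxy)-3,5-dimethoxyphenyl]-3-oxopentanoate | CCOC(=O)CC(=O)CCc1cc(OC)c(OCc2ccccc2)c(OC)c1
F7 | step 4 | ethyl (3S)-5-[4-(benzyloxy)-3,5-dimethoxyphenyl]-3-hydroxypentanoate | CCOC(=O)C[C@H](CCc1cc(OC)c(OCc2ccccc2)c(OC)c1)O
F8 | step 4 | (3S)-5-[4-(benzyloxy)-3,5-dimethoxyphenyl]-3-hydroxy-N-methoxy-N-methylpentanamide | CON(C)C(=O)C[C@H](CCc1cc(OC)c(OCc2ccccc2)c(OC)c1)O
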